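Time is what you must stretch here: the larch run stops at 60.0 s, and the flask is asked at 10 min.

- larch: Z 0.48 M; J 0.48 M; E 1.2 equiv; X 14 mM; G 2.1 mol%; run made earlier
- flask: Z 0.48 M; E 1.20 equiv; X 9.60 mM; G 2.1 mol%; J 0.48 M; time 10 min

- larch (time / s: D / %, Z / %): 10.0: 16.4, 33.7; 15.0: 20.7, 28.4; 25.0: 28.2, 22.5; 30.0: 30.0, 20.4; 40.0: 33.2, 16.0; 50.0: 36.3, 13.3; 60.0: 38.6, 11.2

(readings scatter by 0.5 percentage points)

1. amount of D in percent of the Z and J together charged, at 1.0 min, 3.0 min, 6.0 min and 10 min

- G is single-handed; Z and J are mirror images of each other, charged as a racemate, each of them at the stated concentration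
- steps that have been proposed: E + G + J -> G + Q; E + X -> L; E + G + Z -> G + D
- no earlier run changes the charge of X; that part of a forecast is a guess

Go through the given numbers first, and ask which of them has to be known well.

1. X. In the flask, X can take at most its charge of 9.60 mM, hardly any of the 0.576 M of E. Its speed is a guess, and I count it as gone at once.

2. G. Loading and [Z] are the same in both flasks, so a constant read at this [G] carries over.

3. J. In the larch run, D and Z together read 49.8% at 60.0 s, so Z goes to D. J can take E on its way to Q, and I leave that out.

4. The margin. With rate = k[E][Z], [E] − [Z] stays constant. It is 0.0820 M in the larch run and 0.0864 M in the flask. In the flask, E net of X, 0.566 M, is more than the 0.48 M of Z, so with J left out Z is the limiting reagent.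

5. The number. In the larch run, [Z] falls from 0.324 M to 0.108 M between 10.0 s and 60.0 s. Replacing [E] by its mean gives k = 0.0741 M⁻¹ s⁻¹. The exact integral says ln([E]/[Z]) climbs with slope k times the margin, which gives k = 0.0831 M⁻¹ s⁻¹, the second-order constant of Z and E at this [G]. The mean reads lower by 10.9%, so I keep the exact value.

6. My reckoning. In the flask, [E]/[Z] starts at 1.18, and [Z] is the margin over that ratio less one. D comes to 39.0%, 47.3%, 49.4% and 49.9%.

7. The forecast says 38.8%, 45.8%, 48.3% and 49%. It lies lower than mine at the second reading. It expects that “Q then reaches about 6 points by 10 min”, whereas I leave Q out.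

    E + G + J → G + Q (k = 0.0470 M⁻² s⁻¹)
    E + X → L (k = 6.68 M⁻¹ s⁻¹)
    E + G + Z → G + D (k = 8.16 M⁻² s⁻¹)

8. The flask gives 38.7%, 47.1%, 49.2% and 49.8%, and the forecast stands within the tolerance. At 10.0 min, Z is down to 0.167% of the Z and J together charged, while J stands at 48.4%. Now use 0.0831 M⁻¹ s⁻¹ once more, on the flask at 5.00 min: the ratio gives Z as 0.981%, and the flask holds 1.15%.

The runs were computed with constants of no real substance; noise was put on by code.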